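## Retrosynthetic overview

1. Feature: ring A is a phloroglucinol (oxygen on C5, C7 and C8a) that carries the C4 carbonyl on C4a. Oxygen therefore sits on every second carbon from C8a round ring A to C4 and C2, the mark of a folded poly-β-carbonyl chain. Until ring C exists, the oxygens on C5 and C8a are interchangeable.
2. After removal of the two ring B MOM ethers, O1–C2 and C4a–C8a are cut together. Rings C and A unfold to a 3,5,7-trioxo ester, stored as a 4-hydroxy-2-pyrone (three carbonyls) plus a methyl enol ether at C2 (the fourth).
3. C4a–C4 is cut next, giving the C6-methyl carbanion of doubly deprotonated triacetic acid lactone and an N-acylimidazole.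
4. The C4–C3–C2–ring B acid derives from 3,4-dihydroxyacetophenone: C3–C4 by Claisen condensation with dimethyl carbonate, C3–prenyl by alkylation, C2–OMe by O-methylation.
5. Ring order: ring B and the sacrificial pyrone are bought. Ring A forms first and ring C second, both in one flask.

Key step: step 8

Remark on the chemistry: the C2=C3 enol ether is drawn as the E isomer (carbonyl and methoxy groups on opposite sides) in 7–10 and 13–15. It is assumed that any Z isomer is carried along, because both converge once C2 turns tetrahedral during ring C closure.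

## Route

Step 1
Reactants: 1 3,4-dihydroxyacetophenone
Product: 2 3,4-bis(methoxymethoxy)acetophenone
Conditions: MOMCl, iPr2NEt, CH2Cl2, 0 °C to rt
Reagents that add atoms: chloromethyl methyl ether (MOMCl), COCCl
Why: Double O-alkylation of the catechol by the reactive α-chloro ether under amine base (Williamson-type ether formation) should be clean, and aryl MOM ethers tolerate every base used up to step 8 yet leave under mild acid.

Step 2
Reactants: 2 3,4-bis(methoxymethoxy)acetophenone; 3 dimethyl carbonate
Product: 4 methyl 3-[3,4-bis(methoxymethoxy)phenyl]-3-oxopropanoate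
Conditions: NaH, (MeO)2CO, THF, reflux; AcOH quench
Reagents that add atoms: dimethyl carbonate (compound 3), COC(=O)OC
Why: Crossed Claisen condensation of the methyl ketone enolate with the non-enolisable carbonate forms C3–C4, and irreversible deprotonation of the β-keto ester by NaH pulls the equilibrium to the product.

Step 3
Reactants: 4 methyl 3-[3,4-bis(methoxymethoxy)phenyl]-3-oxopropanoate; 5 prenyl bromide
Product: 6 methyl (±)-2-[3,4-bis(methoxymethoxy)benzoyl]-5-methylhex-4-enoate
Conditions: K2CO3, acetone, 50 °C
Reagents that add atoms: prenyl bromide (compound 5), CC(C)=CCBr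
Why: SN2 C-alkylation of the soft, stabilised β-keto ester enolate at the primary carbon of the allylic bromide sets the C3–prenyl bond, the weak base and one equivalent of 5 holding back a second alkylation; the new stereocentre is racemic and vanishes in step 4.

Step 4
Reactants: 6 methyl (±)-2-[3,4-bis(methoxymethoxy)benzoyl]-5-methylhex-4-enoate
Product: 8 methyl (E)-3-[3,4-bis(methoxymethoxy)phenyl]-3-methoxy-2-(3-methylbut-2-enyl)prop-2-enoate, via potassium enolate 7 (not isolated)
Conditions: KN(SiMe3)2, THF–DMPU, −78 °C; Me2SO4, −78 to 0 °C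
Reagents that add atoms: dimethyl sulfate, COS(=O)(=O)OC; KN(SiMe3)2, C[Si](C)(C)[N-][Si](C)(C)C.[K+] (potassium of 7 only)
Why: O-alkylation of an ambident enolate: a free potassium enolate in the dipolar DMPU medium without any hydrogen-bond donor, a hard sulfate electrophile and a crowded, fully substituted α-carbon all steer the methyl group to oxygen, which turns the C2 carbonyl into an enol ether that carries its own leaving group.

Step 5
Reactants: 8 methyl (E)-3-[3,4-bis(methoxymethoxy)phenyl]-3-methoxy-2-(3-methylbut-2-enyl)prop-2-enoate
Product: 9 (E)-3-[3,4-bis(methoxymethoxy)phenyl]-3-methoxy-2-(3-methylbut-2-enyl)prop-2-enoic acid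
Conditions: LiOH, THF–MeOH–H2O, 55 °C; 1 M HCl to pH 4, 0 °C
Reagents that add atoms: LiOH, [Li+].[OH-]
Why: Ordinary BAc2 saponification of the methyl ester; methoxide exchange at C2 is degenerate in the methanolic medium, the carboxylate once formed resists conjugate attack, and cold acidification to pH 4 only spares the enol ether and the MOM acetals.

Step 6
Reactants: 9 (E)-3-[3,4-bis(methoxymethoxy)phenyl]-3-methoxy-2-(3-methylbut-2-enyl)prop-2-enoic acid
Product: 10 (E)-3-[3,4-bis(methoxymethoxy)phenyl]-1-(imidazol-1-yl)-3-methoxy-2-(3-methylbut-2-enyl)prop-2-en-1-one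
Conditions: CDI, THF, rt; quick cold-water wash
Reagents that add atoms: 1,1'-carbonyldiimidazole (CDI), O=C(n1ccnc1)n1ccnc1
Why: Carboxyl activation with CDI runs through the mixed carbonic anhydride, which loses CO2 to give the N-acylimidazole under neutral conditions that leave enol ether, MOM groups and alkene alone.

Step 7
Reactants: 10 (E)-3-[3,4-bis(methoxymethoxy)phenyl]-1-(imidazol-1-yl)-3-methoxy-2-(3-methylbut-2-enyl)prop-2-en-1-one; 11 triacetic acid lactone (4-hydroxy-6-methyl-2H-pyran-2-one)
Product: 13 6-{(E)-4-[3,4-bis(methoxymethoxy)phenyl]-4-methoxy-3-(3-methylbut-2-enyl)-2-oxobut-3-enyl}-4-hydroxy-2H-pyran-2-one, via dilithiated lactone 12 (not isolated)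
Conditions: 11 (2.2 equiv), LiN(iPr)2 (4.5 equiv), THF, −78 to −20 °C; 10, −78 to 0 °C; AcOH quench
Reagents that add atoms: LiN(iPr)2, CC(C)[N-]C(C)C.[Li+] (lithium of 12 only)
Why: Claisen-type C-acylation of a dianion at its last-formed and most basic site, the C6-methyl carbanion, forms C4a–C4; the imidazolide carbonyl is far more electrophilic than the tetrasubstituted, donor-bearing C2, and the surplus of 12 removes the acidic C4a proton of the product so that its enolate is not attacked again.

Step 8
Reactants: 13 6-{(E)-4-[3,4-bis(methoxymethoxy)phenyl]-4-methoxy-3-(3-methylbut-2-enyl)-2-oxobut-3-enyl}-4-hydroxy-2H-pyran-2-one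
Product: 16 3',4'-bis(methoxymethyl) ether of the target, via open-chain triketo ester 14 (not isolated), via acylphloroglucinol 15 (not isolated)
Conditions: Mg(OMe)2 (6 equiv), MeOH, reflux, Ar; AcOH, 0 °C
Reagents that add atoms: Mg(OMe)2, C[O-].C[O-].[Mg+2] (ester methoxy group of 14 only; it leaves again on the way to 15)
Why: Methoxide attacks the lactone carbonyl of 13 and releases the magnesium-chelated methyl 3,5,7-trioxo ester 14, in which chain C1 to C9 map onto flavone C8a, C8, C7, C6, C5, C4a, C4, C3 and C2. The C4a carbanion then attacks the ester carbon C8a in a Claisen (Dieckmann-type) condensation, a 6-exo-trig closure with the enolate double bond outside the new ring, and loss of methoxide followed by enolisation gives aromatic ring A in 15. One of the two equivalent ortho phenoxides of 15 adds to C2 of the β-methoxy enone (6-endo-trig oxa-Michael addition) and methoxide leaves, which closes ring C; C2 is tetrahedral in the adduct, so the alkene geometry of 13 does not matter, and no stereocentre is created. The closest known reaction types are the Mg(OMe)2-induced Claisen-type cyclisation of 6-(2-oxoalkyl)-4-hydroxy-2-pyrones and 3,5,7-triketo esters to acylphloroglucinols and the addition–elimination closure of 2-hydroxyaryl β-alkoxyvinyl ketones to chromones. The step needs the Claisen fold to outrun the aldol fold (C8 onto C4) and any attack on C2 by C6 or by the C5 enolate oxygen: chelation of the β-dicarbonyl units to divalent magnesium holds the chain in the Claisen fold, C4 is a crowded vinylogous ester carbonyl, and C2 is fully substituted and donor-stabilised. Attack of solvent methoxide at C2 merely swaps methoxy for methoxy.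

Step 9
Reactants: 16 3',4'-bis(methoxymethyl) ether of the target
Product: 17 target
Conditions: HCl (1 M in MeOH), 40 °C
Reagents that add atoms: none
Why: Acid-catalysed transacetalisation of the two aryl MOM ethers to dimethoxymethane; the prenyl group has no neighbouring phenol (it lies between C4=O and a ring B without a 2'-hydroxy group), so chroman formation cannot occur and the mild acid should leave the trisubstituted alkene intact.

## Compound list

1 | 3,4-dihydroxyacetophenone | CC(=O)c1ccc(O)c(O)c1 | starting material
2 | 3,4-bis(methoxymethoxy)acetophenone | CC(=O)c1ccc(OCOC)c(OCOC)c1 | intermediate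
3 | dimethyl carbonate | COC(=O)OC | starting material
4 | methyl 3-[3,4-bis(methoxymethoxy)phenyl]-3-oxopropanoate | COC(=O)CC(=O)c1ccc(OCOC)c(OCOC)c1 | intermediate
5 | prenyl bromide (1-bromo-3-methylbut-2-ene) | CC(C)=CCBr | starting material
6 | methyl (±)-2-[3,4-bis(methoxymethoxy)benzoyl]-5-methylhex-4-enoate (racemic) | COC(=O)C(CC=C(C)C)C(=O)c1ccc(OCOC)c(OCOC)c1 | intermediate
7 | potassium (E)-enolate of 6 (not isolated) | COC(=O)/C(CC=C(C)C)=C(/[O-])c1ccc(OCOC)c(OCOC)c1.[K+] | intermediate
8 | methyl (E)-3-[3,4-bis(methoxymethoxy)phenyl]-3-methoxy-2-(3-methylbut-2-enyl)prop-2-enoate | COC(=O)/C(CC=C(C)C)=C(/OC)c1ccc(OCOC)c(OCOC)c1 | intermediate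
9 | (E)-3-[3,4-bis(methoxymethoxy)phenyl]-3-methoxy-2-(3-methylbut-2-enyl)prop-2-enoic acid | OC(=O)/C(CC=C(C)C)=C(/OC)c1ccc(OCOC)c(OCOC)c1 | intermediate
10 | (E)-3-[3,4-bis(methoxymethoxy)phenyl]-1-(imidazol-1-yl)-3-methoxy-2-(3-methylbut-2-enyl)prop-2-en-1-one | O=C(n1ccnc1)/C(CC=C(C)C)=C(/OC)c1ccc(OCOC)c(OCOC)c1 | intermediate
11 | triacetic acid lactone (4-hydroxy-6-methyl-2H-pyran-2-one) | Cc1cc(O)cc(=O)o1 | starting material
12 | dilithiated triacetic acid lactone, C4 oxide and C6-methyl carbanion (not isolated) | [Li+].[Li+].[CH2-]c1cc([O-])cc(=O)o1 | intermediate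
13 | 6-{(E)-4-[3,4-bis(methoxymethoxy)phenyl]-4-methoxy-3-(3-methylbut-2-enyl)-2-oxobut-3-enyl}-4-hydroxy-2H-pyran-2-one | O=c1cc(O)cc(CC(=O)/C(CC=C(C)C)=C(/OC)c2ccc(OCOC)c(OCOC)c2)o1 | intermediate
14 | methyl (E)-9-[3,4-bis(methoxymethoxy)phenyl]-9-methoxy-8-(3-methylbut-2-enyl)-3,5,7-trioxonon-8-enoate, drawn neutral, present as magnesium chelate (not isolated) | COC(=O)CC(=O)CC(=O)CC(=O)/C(CC=C(C)C)=C(/OC)c1ccc(OCOC)c(OCOC)c1 | intermediate
15 | (E)-3-[3,4-bis(methoxymethoxy)phenyl]-3-methoxy-2-(3-methylbut-2-enyl)-1-(2,4,6-trihydroxyphenyl)prop-2-en-1-one, drawn neutral, present as magnesium phenoxide (not isolated) | O=C(c1c(O)cc(O)cc1O)/C(CC=C(C)C)=C(/OC)c1ccc(OCOC)c(OCOC)c1 | intermediate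
16 | 3',4'-bis(methoxymethyl) ether of the target | CC(C)=CCc1c(-c2ccc(OCOC)c(OCOC)c2)oc2cc(O)cc(O)c2c1=O | intermediate
17 | target | CC(C)=CCc1c(-c2ccc(O)c(O)c2)oc2cc(O)cc(O)c2c1=O | target

## Summary

Total step count: 9.
Longest linear sequence: 9 steps (1 to 17). Compounds 3, 5 and 11 enter as purchased materials.

## Steps most likely to fail

**Step 8 (the fold).**
- What may go wrong:
  - The opened chain may fold the wrong way, either by aldol closure of C8 onto C4 or by attack on the methoxy-bearing C2 by C6 or by the C5 enolate oxygen before ring A exists.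
  - Methoxide may cut the chain by retro-Claisen cleavage.
  - The doubly deprotonated pyrone may open sluggishly.
  - Incomplete closure of ring C is not critical, because the acid of step 9 completes it.
- Fallback, in which ring A is bought instead of folded. It sets out from 10 and rejoins the route at 17. Phloroglucinol is converted with MOMCl and iPr2NEt into 1,3,5-tris(methoxymethoxy)benzene F1. n-BuLi in THF at 0 °C lithiates F1 between two MOM groups (directed ortho-metalation) to give 2-lithio-1,3,5-tris(methoxymethoxy)benzene F2. Addition of F2 to 10 at −78 °C should give (E)-3-[3,4-bis(methoxymethoxy)phenyl]-3-methoxy-2-(3-methylbut-2-enyl)-1-[2,4,6-tris(methoxymethoxy)phenyl]prop-2-en-1-one F3. Methanolic HCl as in step 9 then strips all five MOM groups. A freed ortho phenol closes ring C by the same addition–elimination at C2, and 17 is reached directly.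

**Step 4 (O-methylation).**
- What may go wrong: the ambident enolate may be methylated on carbon, which builds a quaternary C3 and blocks the route.

**Step 7 (acylation of the dianion).**
- What may go wrong:
  - Proton transfer from the acidic product may consume the carbanion.
  - Acylation may occur at the C4 oxygen.
  - The dilithio salt may be poorly soluble.
  - The carbanion may attack the methoxy-bearing alkene carbon instead of the carbonyl group.
- Fallback, in which the pyrone mask is given up and the open chain is made directly. It sets out from 11 and 10 and rejoins the route at 14. Mg(OMe)2 in MeOH at reflux methanolyses 11 to methyl 3,5-dioxohexanoate F4. Three equivalents of LiN(iPr)2 in THF at −78 to 0 °C convert F4 into its soluble and more nucleophilic trilithio derivative F5. The terminal carbanion of F5, used in excess, is acylated by 10 to give 14 after an AcOH quench. Crude 14 is taken at once into Mg(OMe)2 in MeOH, where the fold of step 8 proceeds from its first intermediate.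

## Further compounds

F1 | step 8 | 1,3,5-tris(methoxymethoxy)benzene | COCOc1cc(OCOC)cc(OCOC)c1
F2 | step 8 | 2-lithio-1,3,5-tris(methoxymethoxy)benzene | [Li]c1c(OCOC)cc(OCOC)cc1OCOC
F3 | step 8 | (E)-3-[3,4-bis(methoxymethoxy)phenyl]-3-methoxy-2-(3-methylbut-2-enyl)-1-[2,4,6-tris(methoxymethoxy)phenyl]prop-2-en-1-one | O=C(c1c(OCOC)cc(OCOC)cc1OCOC)/C(CC=C(C)C)=C(/OC)c1ccc(OCOC)c(OCOC)c1
F4 | step 7 | methyl 3,5-dioxohexanoate | CC(=O)CC(=O)CC(=O)OC
F5 | step 7 | trilithio derivative of methyl 3,5-dioxohexanoate | [Li+].[Li+].[Li+].[CH2-]C(=O)[CH-]C(=O)[CH-]C(=O)OC
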